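**Plan**
- **Cuts:** The ethyl ether on O5 and the isopropyl ether on O4' come off last. Ring C is cut at C4–C4a and O1–C2, which separates a ring A phenol from a ring B arylpropiolate. Ring A is then cut at C8–C8a, C6–C7 and C4a–C8a into 3-ethoxycyclobutenone and a prenyl-bearing methyl ynol ether.
- **Enabling feature:** Ring A is a 1,3,5-trioxygenated benzene with three unlike oxygens (O1 on C8a, hydroxyl on C5, methoxy on C7), and the prenylated carbon C8 lies between C7 and C8a. Each oxygen traces to a different component atom: the ketene C=O gives C8a–O1, the ynol ether oxygen sits on C7, and the cyclobutenone enol ether oxygen sits on C5. C8 is the nucleophilic alkyne carbon.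
- **Forward order:** Ring A is built by benzannulation and ring B is carried in preformed from 4-hydroxy-2-methoxybenzaldehyde. O1–C2 is made by oxa-Michael addition, and ring C closes last by acylation at C4a.
- **Stereochemistry:** The target has no stereocentre. The one transient element, the Z geometry of the enol ether, comes from anti addition and disappears when ring C forms.

Key step: step 2

Assumption: 3-ethoxycyclobut-2-en-1-one is taken as a purchasable compound. The β-aryloxyacrylates of steps 6 to 8 are drawn as the Z isomers expected from anti addition, and either geometry should converge on the same flavone because the push–pull alkene isomerises once the acyl group is activated.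

**Step 1**
Reactants: 1 chloroacetaldehyde dimethyl acetal; 2 prenyl bromide (1-bromo-3-methylbut-2-ene)
Product: 4 1-methoxy-5-methylhex-4-en-1-yne, via sodium methoxyacetylide 3 (not isolated)
Conditions: NaNH2 (3.0 equiv), liquid NH3, −33 °C; then 2 (0.95 equiv), −33 °C; NH3 evaporated, pentane/water, distillation under reduced pressure
Reagents that add atoms: none
Why: The amide base strips methanol and hydrogen chloride from the chloroacetal and deprotonates the resulting alkyne (the standard elimination route to metal alkoxyacetylides), the acetylide then displaces the primary allylic bromide by SN2 alkylation, and limiting the amide to three equivalents leaves no base strong enough to isomerise the skipped enyne.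

**Step 2**
Reactants: 5 3-ethoxycyclobut-2-en-1-one; 4 1-methoxy-5-methylhex-4-en-1-yne
Product: 10 5-ethoxy-3-methoxy-2-(3-methylbut-2-enyl)phenol, via vinylketene 6 (not isolated), via vinylcyclobutenone 7 (not isolated), via dienylketene 8 (not isolated), via cyclohexadienone 9 (not isolated)
Conditions: 4 (1.5 equiv), toluene (0.5 M), argon, sealed tube, 80 °C, then 135 °C
Reagents that add atoms: none
Why: Heating opens 5 by four-electron conrotatory cleavage of the C1–C4 bond to (1-ethoxyvinyl)ketene 6, whose electrophilic carbonyl carbon is attacked by the oxygen-free, prenyl-bearing carbon of ynol ether 4 in a polarity-matched [2+2] cycloaddition that gives racemic vinylcyclobutenone 7 and forms C8–C8a and C6–C7. At the higher temperature 7 opens reversibly to dienylketene 8, and the isomer with ketene and ethoxyvinyl arms cis leaves the equilibrium by six-electron disrotatory electrocyclisation, which forms C4a–C8a and closes ring A as dienone 9; tautomerisation to phenol 10 makes the cascade irreversible. The closest known reaction type is the Danheiser benzannulation of cyclobutenones with alkoxyalkynes to resorcinol monoethers, extended here only in that the cyclobutenone carries a 3-alkoxy group and so brings in the third oxygen. The stereocentre of 7 and the alkene geometry of 8 are erased on aromatisation, so nothing has to be controlled there. What the step needs is regio- and chemoselectivity: the donor polarisation of the MeO–C≡C unit dictates that prenyl ends up between the hydroxyl and the methoxy group with no C6 isomer, the ynol ether is a far better ketenophile than the trisubstituted prenyl alkene, and a methyl ynol ether lacks the β-hydrogen needed for retro-ene fragmentation at these temperatures. The excess of 4 should ensure that the ketene is trapped before it can acylate the phenol formed.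

**Step 3**
Reactants: 11 4-hydroxy-2-methoxybenzaldehyde
Product: 12 4-isopropoxy-2-methoxybenzaldehyde
Conditions: 2-bromopropane (1.5 equiv), K2CO3 (1.5 equiv), DMF, 60 °C
Reagents that add atoms: 2-bromopropane, CC(C)Br
Why: Williamson ether synthesis on the acidic para-formyl phenol, giving an isopropyl ether that tolerates organolithium, carbonate, hydroxide and anhydride conditions and is later cleaved by BCl3 in preference to methyl ethers.

**Step 4**
Reactants: 12 4-isopropoxy-2-methoxybenzaldehyde
Product: 13 1-(2,2-dibromoethenyl)-4-isopropoxy-2-methoxybenzene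
Conditions: CBr4 (1.5 equiv), PPh3 (3.0 equiv), CH2Cl2, 0 °C
Reagents that add atoms: carbon tetrabromide, BrC(Br)(Br)Br
Why: Ramirez dibromoolefination (first stage of the Corey–Fuchs sequence), a Wittig-type reaction of the ylide formed in the flask from PPh3 and CBr4 that is reliable on electron-rich benzaldehydes.

**Step 5**
Reactants: 13 1-(2,2-dibromoethenyl)-4-isopropoxy-2-methoxybenzene
Product: 15 methyl 3-(4-isopropoxy-2-methoxyphenyl)prop-2-ynoate, via lithium acetylide 14 (not isolated)
Conditions: n-BuLi (2.1 equiv), THF, −78 °C; then ClCO2Me (1.3 equiv), −78 °C → rt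
Reagents that add atoms: methyl chloroformate, COC(=O)Cl
Why: Second stage of the Corey–Fuchs alkyne synthesis, in which bromine–lithium exchange, 1,2-shift with loss of bromide and deprotonation deliver the lithium acetylide, which is then C-acylated by the chloroformate.

**Step 6**
Reactants: 10 5-ethoxy-3-methoxy-2-(3-methylbut-2-enyl)phenol; 15 methyl 3-(4-isopropoxy-2-methoxyphenyl)prop-2-ynoate
Product: 16 methyl (Z)-3-[5-ethoxy-3-methoxy-2-(3-methylbut-2-enyl)phenoxy]-3-(4-isopropoxy-2-methoxyphenyl)prop-2-enoate
Conditions: 15 (1.2 equiv), Cs2CO3 (0.5 equiv), DMF, 80 °C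
Reagents that add atoms: none
Why: Oxa-Michael (Ruhemann-type) addition of the phenoxide to the aryl-bearing β-carbon of the alkynoate followed by anti protonation places aryloxy and ester cis, forming O1–C2 under basic conditions that mask the phenol next to the prenyl chain and leave C4a free.

**Step 7**
Reactants: 16 methyl (Z)-3-aryloxy-3-arylprop-2-enoate
Product: 17 (Z)-3-[5-ethoxy-3-methoxy-2-(3-methylbut-2-enyl)phenoxy]-3-(4-isopropoxy-2-methoxyphenyl)prop-2-enoic acid
Conditions: LiOH (3 equiv), THF/H2O (3:1), 40 °C; then 1 M HCl, 0 °C, to pH 3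
Reagents that add atoms: lithium hydroxide, [Li+].[OH-]
Why: Ester saponification by acyl–oxygen cleavage, in which the doubly donor-substituted β-carbon resists addition–elimination and the brief cold acidification spares the enol ether and the prenyl group.

**Step 8**
Reactants: 17 (Z)-3-aryloxy-3-arylprop-2-enoic acid
Product: 19 5-ethoxy-2-(4-isopropoxy-2-methoxyphenyl)-7-methoxy-8-(3-methylbut-2-enyl)chromen-4-one, via mixed anhydride 18 (not isolated)
Conditions: (CF3CO)2O (1.1 equiv), CH2Cl2, 0 °C → rt; poured into cold aq. NaHCO3
Reagents that add atoms: none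
Why: Intramolecular Friedel–Crafts acylation through the mixed trifluoroacetic anhydride, in which the tether allows only six-membered closure at C4a because the other ortho position C8 carries the prenyl group, and C4a is activated by the ortho aryloxy, ortho ethoxy and para methoxy groups so that no Lewis or mineral acid is needed and the prenyl alkene meets only dilute CF3CO2H.

**Step 9**
Reactants: 19 5-ethoxy-2-(4-isopropoxy-2-methoxyphenyl)-7-methoxy-8-(3-methylbut-2-enyl)chromen-4-one
Product: 21 target, via bis(dichloroboryl) ether 20 (not isolated)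
Conditions: BCl3 (1 M in CH2Cl2, 3.5 equiv), CH2Cl2, −78 °C → 0 °C; then cold sat. aq. NaHCO3
Reagents that add atoms: none
Why: Lewis-acid ether cleavage in which BCl3 chelates between the C4 carbonyl and the peri 5-ethoxy oxygen so that chloride removes that ethyl group selectively, and it cleaves the secondary isopropyl ether far faster than the unchelated 7- and 2'-methyl ethers, both dealkylations giving alkyl chlorides rather than protic acid so that the prenyl group should survive until the buffered quench.

**Compound list**
1 | chloroacetaldehyde dimethyl acetal | COC(OC)CCl | starting material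
2 | prenyl bromide | CC(C)=CCBr | starting material
3 | sodium methoxyacetylide | COC#[C-].[Na+] | intermediate
4 | 1-methoxy-5-methylhex-4-en-1-yne | COC#CCC=C(C)C | intermediate
5 | 3-ethoxycyclobut-2-en-1-one | CCOC1=CC(=O)C1 | starting material
6 | 3-ethoxybuta-1,3-dien-1-one, the (1-ethoxyvinyl)ketene | C=C(OCC)C=C=O | intermediate
7 | 4-(1-ethoxyethenyl)-3-methoxy-2-(3-methylbut-2-enyl)cyclobut-2-en-1-one (racemic) | O=C1C(CC=C(C)C)=C(OC)C1C(=C)OCC | intermediate
8 | (3E)-5-ethoxy-3-methoxy-2-(3-methylbut-2-enyl)hexa-1,3,5-trien-1-one | O=C=C(CC=C(C)C)/C(OC)=C\C(=C)OCC | intermediate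
9 | 5-ethoxy-3-methoxy-2-(3-methylbut-2-enyl)cyclohexa-2,4-dien-1-one | O=C1CC(OCC)=CC(OC)=C1CC=C(C)C | intermediate
10 | 5-ethoxy-3-methoxy-2-(3-methylbut-2-enyl)phenol | CCOc1cc(O)c(CC=C(C)C)c(OC)c1 | intermediate
11 | 4-hydroxy-2-methoxybenzaldehyde | COc1cc(O)ccc1C=O | starting material
12 | 4-isopropoxy-2-methoxybenzaldehyde | COc1cc(OC(C)C)ccc1C=O | intermediate
13 | 1-(2,2-dibromoethenyl)-4-isopropoxy-2-methoxybenzene | COc1cc(OC(C)C)ccc1C=C(Br)Br | intermediate
14 | lithium (4-isopropoxy-2-methoxyphenyl)acetylide | COc1cc(OC(C)C)ccc1C#[C-].[Li+] | intermediate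
15 | methyl 3-(4-isopropoxy-2-methoxyphenyl)prop-2-ynoate | COC(=O)C#Cc1ccc(OC(C)C)cc1OC | intermediate
16 | methyl (Z)-3-[5-ethoxy-3-methoxy-2-(3-methylbut-2-enyl)phenoxy]-3-(4-isopropoxy-2-methoxyphenyl)prop-2-enoate | COC(=O)/C=C(\Oc1cc(OCC)cc(OC)c1CC=C(C)C)c1ccc(OC(C)C)cc1OC | intermediate
17 | (Z)-3-[5-ethoxy-3-methoxy-2-(3-methylbut-2-enyl)phenoxy]-3-(4-isopropoxy-2-methoxyphenyl)prop-2-enoic acid | OC(=O)/C=C(\Oc1cc(OCC)cc(OC)c1CC=C(C)C)c1ccc(OC(C)C)cc1OC | intermediate
18 | mixed anhydride of 17 with trifluoroacetic acid | FC(F)(F)C(=O)OC(=O)/C=C(\Oc1cc(OCC)cc(OC)c1CC=C(C)C)c1ccc(OC(C)C)cc1OC | intermediate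
19 | 5-ethoxy-2-(4-isopropoxy-2-methoxyphenyl)-7-methoxy-8-(3-methylbut-2-enyl)chromen-4-one | CCOc1cc(OC)c(CC=C(C)C)c2oc(-c3ccc(OC(C)C)cc3OC)cc(=O)c12 | intermediate
20 | 5,4'-bis(dichloroboryloxy) derivative of the flavone | COc1cc(OB(Cl)Cl)ccc1-c1cc(=O)c2c(OB(Cl)Cl)cc(OC)c(CC=C(C)C)c2o1 | intermediate
21 | 5-hydroxy-2-(4-hydroxy-2-methoxyphenyl)-7-methoxy-8-(3-methylbut-2-enyl)chromen-4-one | COc1cc(O)ccc1-c1cc(=O)c2c(O)cc(OC)c(CC=C(C)C)c2o1 | target

**Step count**
- Total: 9 steps.
- Longest linear sequence: 7 steps (steps 3 to 9, from 11).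
- The ring A branch runs over 6 steps (steps 1, 2 and 6 to 9).

**Steps most likely to fail**

**Step 2.** The vinylogous-ester stabilisation of the four-membered ring may raise the onset of ring opening to temperatures at which ketene self-condensation and acylation of the newly formed phenol overtake the cycloaddition.

The fallback sets out from 4 and returns at ketene 6, and hence at 10. It makes the same ketene at room temperature by a photochemical Wolff rearrangement. Ethyl vinyl ether is α-lithiated (t-BuLi, THF) and acylated with N-methoxy-N-methylacetamide to 3-ethoxybut-3-en-2-one F1. Its enolate (LiN(SiMe3)2, THF, −78 °C) is trifluoroacetylated with 2,2,2-trifluoroethyl trifluoroacetate to 5-ethoxy-1,1,1-trifluorohex-5-ene-2,4-dione F2. Methanesulfonyl azide with Et3N and water in MeCN then effects detrifluoroacetylative diazo transfer to 1-diazo-3-ethoxybut-3-en-2-one F3. Irradiation of F3 together with 4 in CH2Cl2 should release 6 with loss of nitrogen. The ynol ether traps 6 as 7, and a short period of heating in toluene carries 7 through 8 and 9 to 10.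

**Step 6.** The alkynoate is deactivated by the ortho and para oxygen donors of ring B, and the phenoxide is flanked by the prenyl chain. The conjugate addition may therefore stall, and long heating may bring ester exchange with the phenoxide.

The fallback sets out from 14 and 10 and returns at 17. It raises the electrophilicity of the acceptor by changing its oxidation level. Acetylide 14 is quenched with DMF to give 3-(4-isopropoxy-2-methoxyphenyl)prop-2-ynal F4. Phenol 10 adds to this far more reactive ynal under DABCO catalysis in MeCN at room temperature to give (Z)-3-[5-ethoxy-3-methoxy-2-(3-methylbut-2-enyl)phenoxy]-3-(4-isopropoxy-2-methoxyphenyl)prop-2-enal F5. Pinnick oxidation (NaClO2, NaH2PO4, large excess of 2-methylbut-2-ene, t-BuOH/H2O) then gives acid 17 directly, so that step 7 is not needed.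

**Step 8.** The CF3CO2H set loose may protonate the prenyl alkene, leading to addition of trifluoroacetate or ring closure onto the 7-methoxy oxygen. The anhydride may also trifluoroacetylate C6 before ring C closes.

The fallback sets out from 10 and 14 and returns at 19. It reverses the order of the two ring C bonds and uses no acid. Phenol 10 is formylated at its only free ortho position under Casnati–Skattebøl conditions (MgCl2, Et3N, paraformaldehyde, MeCN, reflux) to 6-ethoxy-2-hydroxy-4-methoxy-3-(3-methylbut-2-enyl)benzaldehyde F6. Two equivalents of acetylide 14 in THF at −78 °C give racemic 1-[6-ethoxy-2-hydroxy-4-methoxy-3-(3-methylbut-2-enyl)phenyl]-3-(4-isopropoxy-2-methoxyphenyl)prop-2-yn-1-ol F7. MnO2 in CH2Cl2 oxidises it to 1-[6-ethoxy-2-hydroxy-4-methoxy-3-(3-methylbut-2-enyl)phenyl]-3-(4-isopropoxy-2-methoxyphenyl)prop-2-yn-1-one F8. Catalytic DMAP in DMF then triggers the 6-endo-dig intramolecular oxa-Michael closure of O1–C2 to 19.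

**Further compounds**
F1 | step 2 | 3-ethoxybut-3-en-2-one | CC(=O)C(=C)OCC
F2 | step 2 | 5-ethoxy-1,1,1-trifluorohex-5-ene-2,4-dione | C=C(OCC)C(=O)CC(=O)C(F)(F)F
F3 | step 2 | 1-diazo-3-ethoxybut-3-en-2-one | C=C(OCC)C(=O)C=[N+]=[N-]
F4 | step 6 | 3-(4-isopropoxy-2-methoxyphenyl)prop-2-ynal | O=CC#Cc1ccc(OC(C)C)cc1OC
F5 | step 6 | (Z)-3-[5-ethoxy-3-methoxy-2-(3-methylbut-2-enyl)phenoxy]-3-(4-isopropoxy-2-methoxyphenyl)prop-2-enal | O=C/C=C(\Oc1cc(OCC)cc(OC)c1CC=C(C)C)c1ccc(OC(C)C)cc1OC
F6 | step 8 | 6-ethoxy-2-hydroxy-4-methoxy-3-(3-methylbut-2-enyl)benzaldehyde | CCOc1cc(OC)c(CC=C(C)C)c(O)c1C=O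
F7 | step 8 | 1-[6-ethoxy-2-hydroxy-4-methoxy-3-(3-methylbut-2-enyl)phenyl]-3-(4-isopropoxy-2-methoxyphenyl)prop-2-yn-1-ol (racemic) | CCOc1cc(OC)c(CC=C(C)C)c(O)c1C(O)C#Cc1ccc(OC(C)C)cc1OC
F8 | step 8 | 1-[6-ethoxy-2-hydroxy-4-methoxy-3-(3-methylbut-2-enyl)phenyl]-3-(4-isopropoxy-2-methoxyphenyl)prop-2-yn-1-one | CCOc1cc(OC)c(CC=C(C)C)c(O)c1C(=O)C#Cc1ccc(OC(C)C)cc1OC
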